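## Retrosynthetic overview

1. Feature used: in the bicyclo[3.2.1]octane (C8, C9, C11–C16) the tertiary C13–OH is β to the C15 ketone, which is an aldol retron across C13–C16. C8 is the central carbon of the C7/C15 β-keto lactone and also stands 1,4 (dissonant) to C13=O.
2. Ring D: retro-aldol at C13–C16 leads to the 8-propanoyl cyclohexanone 18. Ring C: C8–C14 is cut between two enolate carbons, which leads to spiro lactone 16 with a 3-oxobutyl chain on C9. The forward reaction is an oxidative enolate coupling that sets quaternary C8.
3. C9–C11 comes from a copper-mediated 1,4-addition to the alkylidene β-keto lactone 11. The δ-lactone ring (C9–C10 and O–C7) comes from the alkoxide–enolate dianion of 6 and the methoxymethylene keto ester 8, which sets quaternary C10.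
4. Ring A with C5, C6 and C20 comes from a desymmetrising Cu-catalysed conjugate addition/formaldehyde aldol on 4,4-dimethylcyclohexadienone. CH2SiMe2Ph serves as the masked C6H2OH.
5. Ring order: A (bought) → δ-lactone → C → D. C16 (endo methyl) is set last by kinetic protonation.

Key step: step 7

Assumptions: ent-kaurane numbering of the target (5R,8S,9S,10S,13S,16R) is used for all compounds; the C16 methyl group points endo (towards C11/C12) and is taken to be the less stable epimer of an epimerisable centre, so it is set last; the ligand enantiomer in step 2 is chosen to give (5S)-6 and would be confirmed on the first run.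

## Route

Step 1
Reactants: 1 4,4-dimethylcyclohex-2-en-1-one
Product: 2 4,4-dimethylcyclohexa-2,5-dien-1-one
Conditions: DDQ, 1,4-dioxane, reflux
Reagents that add atoms: none
Why: DDQ dehydrogenation of an enone by hydride abstraction from its dienol is the standard entry to this cross-conjugated dienone, and the quaternary C4 rules out aromatisation.

Step 2
Reactants: 2 4,4-dimethylcyclohexa-2,5-dien-1-one; 3 (chloromethyl)dimethyl(phenyl)silane
Product: 6 (5S,6R)-5-{[dimethyl(phenyl)silyl]methyl}-6-(hydroxymethyl)-4,4-dimethylcyclohex-2-en-1-one, via silylmethyl Grignard reagent 4 (not isolated), via chloromagnesium dienolate 5 (not isolated)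
Conditions: 3, Mg, Et2O; then 2, CuBr·SMe2 (5 mol %), Josiphos (6 mol %; ligand enantiomer chosen for (5S)-6), t-BuOMe, −75 °C; CH2O (gas, cracked paraformaldehyde), −75 °C; aq NH4Cl
Reagents that add atoms: formaldehyde C=O
Why: A copper-catalysed enantioselective conjugate addition of a Grignard reagent (ferrocenyl diphosphine ligand) desymmetrises the prochiral dienone by attack on one of the two enantiotopic faces of a β-carbon and so sets C5, the silylmethyl group being a masked C6 hydroxymethyl, and the regiodefined magnesium enolate is trapped by formaldehyde in a tandem aldol addition that brings in C20 anti to the new arm (this C10 configuration is erased in step 4).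

Step 3
Reactants: 7 methyl 3-oxopentanoate
Product: 8 methyl 2-(methoxymethylidene)-3-oxopentanoate (E/Z mixture)
Conditions: HC(OMe)3, Ac2O, 120 °C
Reagents that add atoms: trimethyl orthoformate COC(OC)OC
Why: Alkoxymethylenation of an active methylene compound with an orthoformate in acetic anhydride gives the push–pull alkene that carries C7, C8, C9 and C15–C17.

Step 4
Reactants: 6 hydroxymethyl ketone; 8 methyl 2-(methoxymethylidene)-3-oxopentanoate
Product: 11 (6S,11R)-11-{[dimethyl(phenyl)silyl]methyl}-10,10-dimethyl-4-propanoyl-2-oxaspiro[5.5]undeca-4,8-diene-3,7-dione (kaurane 5R,10S), via dilithium alkoxide-dienolate 9 (not isolated), via open-chain alkylidene keto ester 10 (not isolated)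
Conditions: LDA (2.2 equiv), THF, −78 → −40 °C; 8, −78 → 0 °C; AcOH; crude, PPTS (cat.), PhMe, 80 °C
Reagents that add atoms: none
Why: Double deprotonation gives a Fráter–Seebach-type dianion whose β-oxygen is a non-leaving lithium alkoxide, its only enolisable carbon C10 adds to 8 by Michael addition–elimination as ketone enolates do with alkoxymethylene malonates, attack anti to the pseudoaxial C5 silylmethyl arm places C9 trans and C20 cis to C6, and acid-catalysed loss of methanol (with E/Z equilibration) closes the δ-lactone.

Step 5
Reactants: 11 spiro alkylidene β-keto lactone; 12 2-(2-bromoethyl)-2-methyl-1,3-dioxolane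
Product: 15 (5R,9R,10S)-9-[2-(2-methyl-1,3-dioxolan-2-yl)ethyl] β-keto lactone (C8 epimers and enol), via dioxolanylethyl Grignard reagent 13 (not isolated), via bromomagnesium enolate 14 (not isolated)
Conditions: 12, Mg, THF; CuBr·SMe2 (20 mol %), THF, −78 °C, then 11; aq NH4Cl
Reagents that add atoms: none
Why: The copper-catalysed conjugate addition of the Grignard reagent picks the doubly activated C8=C9 bond over the singly activated neopentyl C2=C3 enone, and it approaches the lactone face that carries the flat C1 carbonyl, anti to C5 and its silylmethyl arm, which sets C9 with C11 cis to C1.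

Step 6
Reactants: 15 dioxolane β-keto lactone
Product: 16 (5R,9R,10S)-11-{[dimethyl(phenyl)silyl]methyl}-10,10-dimethyl-5-(3-oxobutyl)-4-propanoyl-2-oxaspiro[5.5]undec-8-ene-3,7-dione (C8 epimers and enol)
Conditions: 1 M HCl, THF, rt
Reagents that add atoms: water O
Why: Acid-catalysed acetal hydrolysis frees the methyl ketone while the aryl silane, the lactone and the enone are inert to dilute acid at room temperature.

Step 7
Reactants: 16 3-oxobutyl β-keto lactone
Product: 18 (5R,8S,9S,10S)-triketo lactone with ring C closed (8-propanoyl, 13-oxo, lactone/ring C cis-fused), via dilithium bis-enolate 17 (not isolated)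
Conditions: LDA (2.3 equiv), THF, −78 °C; FeCl3 (2.3 equiv) in DMF, −78 °C → rt
Reagents that add atoms: none
Why: LDA first forms the stabilised C8 enolate of the β-keto lactone and then, under kinetic control, the terminal C14 enolate of the methyl ketone; Fe(III) oxidises the more electron-rich ketone enolate to an α-keto radical that adds to C8 of the neighbouring enolate, and a second Fe(III) oxidises the resulting ketyl to the C15 ketone. The closest known reaction type is the intramolecular oxidative heterocoupling of a ketone enolate with a malonate or β-keto ester enolate by iron(III) or copper(II) salts, which also builds quaternary carbons. Ring C closes 6-exo-trig with respect to the C8=C15(O) enolate bond, whereas coupling through the internal C12 enolate would need a four-membered ring and is unproductive. The new quaternary centre C8 is controlled by C9: allylic strain with the planar enolate holds the C11 chain pseudoaxial on the C1 face and the other face is covered by C5 and its silylmethyl arm, so C14 bonds on the face of C11, the ring fusion is cis and the propanoyl group ends anti. The step needs chemoselectivity against the A-ring enone, which has no enolisable hydrogen and is an electron-poor neopentyl acceptor mismatched with the electrophilic radical. The coupling joins two carbons of like (nucleophilic) polarity and so creates the dissonant C15/C13 1,4-diketone that no enolate–acceptor pairing can give.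

Step 8
Reactants: 18 triketo lactone
Product: 19 (5R,8S,9S,10S,13S)-13-hydroxy-15-oxo bicyclo[3.2.1]octane spirolactone with 6-SiMe2Ph (C16 epimers)
Conditions: KOt-Bu (0.3 equiv), t-BuOH–THF, 0 °C
Reagents that add atoms: none
Why: In this intramolecular aldol addition of a 1,4-diketone under thermodynamic control, only the C16 enolate attacking C13 gives the little-strained bicyclo[3.2.1]octane, the bridge geometry fixes C13, Bredt's rule bars dehydration, the bulky base avoids retro-Claisen cleavage, and C16 is left at equilibrium for correction in step 10.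

Step 9
Reactants: 19 silyl aldol product
Product: 20 C16-epimeric mixture of the target diol
Conditions: Hg(OAc)2, AcOOH, AcOH, rt
Reagents that add atoms: peracetic acid CC(=O)OO
Why: The Fleming–Tamao oxidation (mercuridesilylation of the phenyl group, then a peracid-induced 1,2-shift from silicon to oxygen) turns C6–Si into C6–OH under acidic, non-nucleophilic conditions that spare the β-keto lactone, the tertiary alcohol and the electron-poor enone.

Step 10
Reactants: 20 C16-epimeric diol
Product: 22 target CNP0533761.1 (5R,8S,9S,10S,13S,16R), via tris(trimethylsilyl) enol ether 21 (not isolated)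
Conditions: TMSOTf, Et3N, CH2Cl2, 0 °C; then HF·pyridine, THF, −40 → 0 °C
Reagents that add atoms: none
Why: Soft enolisation can only give the C15=C16 enol silane because no other carbonyl has an α-hydrogen, both hydroxyls are capped at the same time, and kinetic protonation on desilylation comes from the open exo face (the side of C14) of the bicyclo[3.2.1]octene, which places H-16 exo and the methyl group endo as in the target.

## Compound list

1 | 4,4-dimethylcyclohex-2-en-1-one | CC1(C)CCC(=O)C=C1 | starting material
2 | 4,4-dimethylcyclohexa-2,5-dien-1-one | CC1(C)C=CC(=O)C=C1 | intermediate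
3 | (chloromethyl)dimethyl(phenyl)silane | C[Si](C)(CCl)c1ccccc1 | starting material
4 | {[dimethyl(phenyl)silyl]methyl}magnesium chloride | C[Si](C)(C[Mg]Cl)c1ccccc1 | intermediate
5 | chloromagnesium dienolate of the 1,4-adduct (C5 as in 6) | C1=C(O[Mg]Cl)C=CC(C)(C)[C@H]1C[Si](C)(C)c1ccccc1 | intermediate
6 | (5S,6R)-5-{[dimethyl(phenyl)silyl]methyl}-6-(hydroxymethyl)-4,4-dimethylcyclohex-2-en-1-one | OC[C@@H]1C(=O)C=CC(C)(C)[C@H]1C[Si](C)(C)c1ccccc1 | intermediate
7 | methyl 3-oxopentanoate | CCC(=O)CC(=O)OC | starting material
8 | methyl 2-(methoxymethylidene)-3-oxopentanoate (E/Z) | CCC(=O)C(=COC)C(=O)OC | intermediate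
9 | dilithium alkoxide-dienolate of 6 | [Li]OCC1=C(O[Li])C=CC(C)(C)[C@H]1C[Si](C)(C)c1ccccc1 | intermediate
10 | open-chain alkylidene keto ester, C10 quaternary (C9 trans, C20H2OH cis to C6) | COC(=O)C(C(=O)CC)=C[C@]1(CO)C(=O)C=CC(C)(C)[C@H]1C[Si](C)(C)c1ccccc1 | intermediate
11 | (6S,11R)-11-{[dimethyl(phenyl)silyl]methyl}-10,10-dimethyl-4-propanoyl-2-oxaspiro[5.5]undeca-4,8-diene-3,7-dione | CCC(=O)C1=C[C@]2(COC1=O)C(=O)C=CC(C)(C)[C@H]2C[Si](C)(C)c1ccccc1 | intermediate
12 | 2-(2-bromoethyl)-2-methyl-1,3-dioxolane | CC1(CCBr)OCCO1 | starting material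
13 | [2-(2-methyl-1,3-dioxolan-2-yl)ethyl]magnesium bromide | CC1(CC[Mg]Br)OCCO1 | intermediate
14 | bromomagnesium enolate of 15 | CC1(OCCO1)CC[C@@H]2C(=C(CC)O[Mg]Br)C(=O)OC[C@]23C(=O)C=CC(C)(C)[C@H]3C[Si](C)(C)c1ccccc1 | intermediate
15 | 9-[2-(2-methyl-1,3-dioxolan-2-yl)ethyl] β-keto lactone, C11 cis to C1 (C8 undefined) | CC1(OCCO1)CC[C@@H]2C(C(=O)CC)C(=O)OC[C@]23C(=O)C=CC(C)(C)[C@H]3C[Si](C)(C)c1ccccc1 | intermediate
16 | 9-(3-oxobutyl) β-keto lactone (C8 undefined) | CC(=O)CC[C@@H]1C(C(=O)CC)C(=O)OC[C@]12C(=O)C=CC(C)(C)[C@H]2C[Si](C)(C)c1ccccc1 | intermediate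
17 | dilithium bis-enolate of 16 (C8=C15 and C13=C14) | C=C(O[Li])CC[C@@H]1C(=C(CC)O[Li])C(=O)OC[C@]12C(=O)C=CC(C)(C)[C@H]2C[Si](C)(C)c1ccccc1 | intermediate
18 | (5R,8S,9S,10S)-8-propanoyl-13-oxo triketo lactone, ring C cis-fused to the lactone | CCC(=O)[C@]12CC(=O)CC[C@H]1[C@]1(COC2=O)C(=O)C=CC(C)(C)[C@H]1C[Si](C)(C)c1ccccc1 | intermediate
19 | (5R,8S,9S,10S,13S)-13-hydroxy-15-oxo tetracycle with 6-SiMe2Ph (C16 epimers) | CC1C(=O)[C@]23C[C@@]1(O)CC[C@H]2[C@]1(COC3=O)C(=O)C=CC(C)(C)[C@H]1C[Si](C)(C)c1ccccc1 | intermediate
20 | 6,13-diol, C16 epimers of the target | CC1C(=O)[C@]23C[C@@]1(O)CC[C@H]2[C@]1(COC3=O)C(=O)C=CC(C)(C)[C@H]1CO | intermediate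
21 | 6-O,13-O,15-O-tris(trimethylsilyl) Δ15 enol ether | CC1=C(O[Si](C)(C)C)[C@]23C[C@@]1(O[Si](C)(C)C)CC[C@H]2[C@]1(COC3=O)C(=O)C=CC(C)(C)[C@H]1CO[Si](C)(C)C | intermediate
22 | CNP0533761.1 | C[C@H]1C(=O)[C@]23C[C@@]1(O)CC[C@H]2[C@]1(COC3=O)C(=O)C=CC(C)(C)[C@H]1CO | target

## Step count and risks

Total step count: 10. Longest linear sequence: 9 (steps 1, 2, 4–10).

**Step 7 (key step).**
- What may go wrong: intermolecular coupling of the oxidised enolates, halogen transfer to C8, incomplete or non-regioselective second enolisation, or closure on the wrong face of C8.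
- Fallback, from 11 (steps 5 and 6 are then skipped): a Diels–Alder reaction with 2-methoxy-3-(phenylsulfanyl)buta-1,3-diene F1 is used. In this diene sulfur outweighs oxygen in directing regiochemistry, so the sulfur-bearing carbon ends para to C8. Suprafacial addition to C8=C9 from the C1 face should give the cis-fused enol ether adduct F2.
- Dilute acid hydrolysis gives the 12-(phenylsulfanyl) ketone F3. Reductive desulfurisation with SmI2/MeOH returns to the route at 18.

**Step 4.**
- What may go wrong: proton transfer between the hindered dianion and the acidic keto ester, retro-aldol loss of formaldehyde from the lithium aldolate, O-attack instead of C-attack, or poor facial selectivity at C10.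
- Fallback, from 6: TBSOTf/Et3N gives the bis-silyl compound F4 (C20 silyl ether and C1 silyl dienol ether). A Mukaiyama-type reaction with trimethyl orthoformate and BF3·OEt2 at −78 °C brings in C9 as a small dimethoxycarbenium ion anti to the C5 arm and gives the α-(dimethoxymethyl) ketone F5.
- HF·pyridine frees the C20 alcohol F6. DMAP-catalysed transesterification with 7 in hot toluene gives the β-keto ester F7.
- Aqueous TFA unmasks the aldehyde F8. Piperidinium acetate then closes the ring by intramolecular Knoevenagel condensation, which returns to the route at 11.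

**Step 2.**
- What may go wrong: poor discrimination of the enantiotopic faces of a β-carbon, sluggish transfer of the α-silyl group to a neopentyl position, or competing 1,2-addition.
- Fallback, from 2: the same addition–aldol sequence with an achiral copper(I) salt gives the racemic trans hydroxy ketone F9.
- A lipase (serine hydrolase class) with vinyl acetate in t-BuOMe is used for kinetic resolution of the primary alcohol. It is run so that the unwanted enantiomer is converted to the acetate F10, and unreacted 6 is separated by chromatography and re-enters the route at 6.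

## Further compounds

F1 | step 7 | 2-methoxy-3-(phenylsulfanyl)buta-1,3-diene | C=C(OC)C(=C)Sc1ccccc1
F2 | step 7 | Diels–Alder adduct, 13-methoxy-12-(phenylsulfanyl) Δ12 enol ether of the ring C system | CCC(=O)[C@]12CC(OC)=C(Sc3ccccc3)C[C@H]1[C@]1(COC2=O)C(=O)C=CC(C)(C)[C@H]1C[Si](C)(C)c1ccccc1
F3 | step 7 | 12-(phenylsulfanyl) derivative of 18 (C12 undefined) | CCC(=O)[C@]12CC(=O)C(Sc3ccccc3)C[C@H]1[C@]1(COC2=O)C(=O)C=CC(C)(C)[C@H]1C[Si](C)(C)c1ccccc1
F4 | step 4 | bis-TBS derivative of 6 (C20 ether, C1 dienol ether) | CC(C)(C)[Si](C)(C)OCC1=C(O[Si](C)(C)C(C)(C)C)C=CC(C)(C)[C@H]1C[Si](C)(C)c1ccccc1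
F5 | step 4 | α-(dimethoxymethyl) ketone with C20 OTBS | COC(OC)[C@]1(CO[Si](C)(C)C(C)(C)C)C(=O)C=CC(C)(C)[C@H]1C[Si](C)(C)c1ccccc1
F6 | step 4 | α-(dimethoxymethyl)-α-(hydroxymethyl) ketone | COC(OC)[C@]1(CO)C(=O)C=CC(C)(C)[C@H]1C[Si](C)(C)c1ccccc1
F7 | step 4 | C20 3-oxopentanoate ester of F6 | COC(OC)[C@]1(COC(=O)CC(=O)CC)C(=O)C=CC(C)(C)[C@H]1C[Si](C)(C)c1ccccc1
F8 | step 4 | C9 aldehyde from F7 | O=C[C@]1(COC(=O)CC(=O)CC)C(=O)C=CC(C)(C)[C@H]1C[Si](C)(C)c1ccccc1
F9 | step 2 | racemic trans hydroxy ketone (rac-6) | OCC1C(=O)C=CC(C)(C)C1C[Si](C)(C)c1ccccc1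
F10 | step 2 | acetate of ent-6 | CC(=O)OC[C@H]1C(=O)C=CC(C)(C)[C@@H]1C[Si](C)(C)c1ccccc1
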